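## Structural features

The target is a bicyclic diterpenoid acid of the labdane type in the enantio series. It is a trans-fused decalin: ring A (C1–C5, C10) carries two methyl groups on C4, and ring B (C5–C10) carries an acetoxy group on C6, the C7=C8 double bond conjugated to the C17 carboxylic acid on C8, and an (E)-3-methylpenta-2,4-dienyl chain (C11–C16) on C9. Four stereocentres lie in a row along ring B, C9–C10–C5–C6 (9S,10S,5R,6S). The C10 methyl, the C9 chain and the 6-acetoxy group are on one face (called β below), H-5 is on the other, and the acetoxy group is axial and syn to the C10 methyl and to one C4 methyl. C10 is quaternary and lies between the tertiary C9 and C5, which is itself bonded to the quaternary C4, so the crowded array C4–C5–C10–C9 is the real difficulty, together with placing oxygen on the more hindered face of C6. Fragile elements are the hindered allylic acetate (it cannot survive hydrolysis of a C17 ester), the acid- and oxidant-sensitive diene, and C9–H, which becomes vinylogously acidic whenever C6 is a carbonyl. Ring A with C4, C5 and C10 is already present in 2,2,6-trimethylcyclohexanone, where C5 is the carbonyl carbon and C10 the only enolisable α-carbon. The key step uses this: C10 attacks C9 and C5 is attacked by C6, so the remaining ring B carbons C6–C9, with C17 on C8 and C11/C12 on C9, arrive as one alkylidene acetoacetate.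

## Logic of the disconnections

23 ⇒ 21 (through 22). The acyl C–O bond at O6 is cut. The acetate is the group least able to survive hydroxide, ylides or hydride, so it goes on last. All earlier chemistry can then run on a free alcohol and a methyl ester. The forward step must acylate an axial hydroxyl flanked by two syn-axial methyl groups while the acid is only transiently tied up.

21 ⇒ 20. The ester O–CH3 unit at C17 is restored. C17 travels as a methyl ester from 4 onward because the ester activates the annulation and later directs enolisation. The forward step must hydrolyse a shielded conjugated ester without moving C7=C8 or touching the diene.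

20 ⇒ 19 ⇒ 18. C14=C15 and then C12=C13 are cut. Two carbonyl olefinations build the diene: a stabilised ylide gives the E-trisubstituted alkene, a non-stabilised one the terminal methylene. The side chain shrinks to a two-carbon aldehyde arm on C9. Both olefinations must tolerate the free 6-hydroxyl and the ring B enoate.

18 ⇒ 17 ⇒ 16. No C–C bond is cut; C12 goes back from aldehyde to alcohol to silyl ether. A protected primary alcohol is the form in which C12 can pass through acid, peracid and hydride. The forward oxidation must take the primary alcohol of 17 and leave the secondary allylic one.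

16 ⇒ 15. The C6–H bond is cut. The axial 6β-alcohol is the expected product of hydride attack on a 6-ketone from the open α face, so the C6 stereocentre reduces to a carbonyl. The forward step must be a 1,2-reduction of an enone that is also a γ-keto enoate.

15 ⇒ 13 ⇒ 12 (through 14). The C5–H bond and the C6 carbonyl are traced back to a C5–C6 epoxide and then to the C5=C6 alkene. This 1,2-transposition brings oxygen to C6 from an alkene that the annulation leaves behind, and reduces two stereocentres to a diene. It demands epoxidation of the γ,δ- and not the α,β-double bond, from the α face; hydride and not carbon migration to C5; and equilibration of C5 to the trans fusion without disturbing C9.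

12 ⇒ 11 ⇒ 10. The C7–H bond is replaced by C7–O. The carbonyl oxygen that the annulation leaves on C7 is removed through its enol triflate, so 10 is a direct annulation product. The forward steps need O-sulfonylation toward C8 and a reduction that spares the diene.

10 ⇒ 3 + 6 (through 7, 8 and 9). C5=C6 and C9–C10 are cut, a retro-aldol condensation and a retro-Michael addition. One ring and two stereocentres disappear and the molecule divides into ring A and a six-carbon chain. The forward step demands absolute control at C10, the cis relationship of C11 and the C10 methyl, and ring closure on a carbonyl between two quaternary carbons.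

3 ⇒ 1 + 2 and 6 ⇒ 4 + 5. C5=N and C8=C9 are cut. Both are condensations of bought components. The first needs forcing because the carbonyl is hindered; the second needs mild conditions because the product is a reactive acceptor with γ-hydrogens.

## Other disconnections considered

Alternative 1: The cut runs through C7–C8 and C9–C10, so ring B is made first and ring A is attached afterwards.
- **Forward key step.** (Z)-2,4-bis(trimethylsilyloxy)penta-1,3-diene A2 (C7, C6, C5, C10) would add to the fumaric ester imide A3 (C8, C9) under Cu(OTf)2 with a chiral bis(oxazoline) ligand (divalent copper chelated by the imide). Loss of the silyloxy group from C10 on work-up would give cyclohexenone A1: ketone at C6, alkene C5=C10, ester (C17) on C8 and imide carbonyl (C11) on C9, trans.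
- **In its favour.** Absolute configuration comes from a catalyst. The C6 oxygen is present from the first step, where the chosen route spends steps 4 to 8 moving oxygen from C7 to C6; on this point the alternative is clearly better. C17 and C11 arrive differentiated.
- **Against it here.** A1 contains neither the quaternary C10 nor ring A. C1 would have to add to the β-methyl enone carbon trans to the C9 substituent (the favourable sense). The C4–C5 bond, which joins the carbon bearing two methyl groups to C5, would then have to be closed late in a crowded intermediate. C11 must be reduced from acyl to methylene without touching C17, and C8 and C9 of A1 are both epimerisable.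
- **Comparison.** On structure, the chosen plan buys the crowded half (ring A with C4) and builds the less substituted ring; the alternative does the reverse. On mechanism, the alternative is equal in forming C9–C10 in its key step and better in being catalytic, but leaves C10 as an sp2 carbon. On step economy, ring A and the adjustment at C11 should cost more operations than the chosen route saves at C6, so it is expected to be longer than 14 steps.

Alternative 2: The cut is at C5–C10 and C8–C9, so both rings come from the open-chain trienal A5 in one intramolecular Diels–Alder reaction.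
- **Forward key step.** Me2AlCl on the aldehyde of A5 would make the (E)-3-methyl enal (C9=C10) add across the 2-silyloxydiene C5=C6–C7=C8 through the C1–C4 tether to give A4.
- **In its favour.** Two rings, two C–C bonds and four stereocentres form at once, which is better ring-forming economy than the chosen plan. The cis relationship of the C9 substituent and the C10 methyl follows stereospecifically from the enal geometry, which is more secure than the transition-state preference step 3 relies on. The silyl enol ether puts oxygen on C6 and the cycloaddition sets the trans fusion directly, so neither the oxygen transposition nor the C5 equilibration would be needed; this too is better.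
- **Against it here.** The dienophile is a β,β-disubstituted enal and the diene terminus C5 is next to the quaternary C4, so C5–C10 must form between two very crowded carbons. Absolute control would need a chiral acid or amine catalyst, for which trisubstituted enals are poor substrates. A5 needs a long linear synthesis with three defined double bonds. C11 arrives as a formyl group, one carbon short, and C17 arrives at the alcohol level.
- **Comparison.** On structure it is equal or better (same C9/C10 relationship, C5 and C6 handled directly). On mechanism it is better for relative and weaker for absolute stereocontrol than the auxiliary-controlled Michael addition. On step economy, the saving after the cycloaddition is expected to be used up by the route to A5, the homologation at C11 and the oxidation at C17.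

Alternative 3: The cut is at C1–C10 and C9–C11 on a preformed ring B, 3-methylcyclohex-2-en-1-one A7 (its carbonyl is C8); no ring closes in the key step.
- **Forward key step.** A copper-catalysed asymmetric 1,4-addition (CuBr·SMe2 with a chiral diphosphine) of Grignard reagent A8 to A7 would create the quaternary C10. The magnesium enolate would be alkylated at C9 by bromide A9 anti to the larger chain, that is cis to the methyl, to give A6.
- **In its favour.** The quaternary centre is made catalytically, which is better than a stoichiometric auxiliary even though the amine of step 1 is recovered. The C9 chain enters as a robust alkyne holding C11–C13 and a methyl. The C8 carbonyl is well placed to become the C7=C8–C17 enoate through enol triflate carbonylation.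
- **Against it here.** Ring A must be closed later at the crowded C4–C5 bond, which first requires moving oxygen to C6 to activate C5. The trisubstituted (E)-diene must come from an internal alkyne whose two ends are nearly alike. Alkylation of a hindered magnesium enolate next to a quaternary carbon may be sluggish and only moderately selective.
- **Comparison.** On structure it is equal in fixing C9 and C10 early, but the chosen plan has ring A from the start and closes ring B with both stereocentres in one step. On mechanism the alternative is better for enantiocontrol economy. On step economy, oxygen transposition, ring A closure and diene construction after the key step suggest a similar or somewhat greater length.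

Key step: step 3

**Remarks on the chemistry (conventions, assumption and corrections)**
- Locants are those of the labdane skeleton (C17 = carboxyl carbon on C8, C20 = methyl on C10). β means the face of ring B that carries the C10 methyl; α is the opposite face.
- Assumption: 5 is bought as such.
- The condensation product of 1 and 2 is written as imine 3, the stable tautomer. The secondary enamine 7 is its reacting form and is numbered as an in-situ species.
- The Knoevenagel product 6 forms as an E/Z mixture and is used as such; the stereochemical argument of step 3 does not depend on its geometry.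
- C8 of 10 is drawn 8R (trans to the C9 arm) but is enolisable and uncontrolled; only C9 and C10 are set in step 3.
- The C12 oxygen carries a tert-butyldiphenylsilyl group in place of a tert-butyldimethylsilyl group, which would not be expected to survive the aqueous acid and hot TsOH of step 3.
- The hydride shift of step 7 first gives the cis-fused ketone 14, so the equilibration to 15 is written into that step.

## Route

Step 1
Reactants: 1 2,2,6-trimethylcyclohexanone (racemic); 2 (R)-1-phenylethylamine
Product: 3 (R)-N-(2,2,6-trimethylcyclohexylidene)-1-phenylethanamine (imine; both C6 epimers)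
Conditions: TiCl4 (0.55 equiv), Et3N (2.5 equiv), PhMe, 0 → 110 °C
Reagents that add atoms: none
Why: Imine condensation of a hindered ketone, with TiCl4 acting as activator and water scavenger; the stereocentre of 1 is irrelevant because 3 equilibrates with enamine 7, which can form only toward the methyl-bearing carbon (future C10) since the other α-carbon (future C4) is quaternary.

Step 2
Reactants: 4 methyl acetoacetate; 5 3-(tert-butyldiphenylsilyloxy)propanal
Product: 6 methyl 2-acetyl-5-(tert-butyldiphenylsilyloxy)pent-2-enoate (E/Z mixture)
Conditions: piperidine (0.1 equiv), AcOH (0.1 equiv), 4 Å molecular sieves, CH2Cl2, 0 °C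
Reagents that add atoms: none
Why: Knoevenagel condensation under piperidinium acetate catalysis; low temperature and a slight excess of aldehyde limit double Michael addition and deconjugation, and the product is used at once.

Step 3
Reactants: 3 (R)-N-(2,2,6-trimethylcyclohexylidene)-1-phenylethanamine; 6 methyl 2-acetyl-5-(tert-butyldiphenylsilyloxy)pent-2-enoate (E/Z mixture)
Product: 10 methyl (1R,2R,8aS)-1-[2-(tert-butyldiphenylsilyloxy)ethyl]-5,5,8a-trimethyl-3-oxo-1,2,3,5,6,7,8,8a-octahydronaphthalene-2-carboxylate (labdane locants: 5-en-7-one), via secondary enamine 7 (not isolated), via Michael adduct imine 8 (not isolated), via 1,5-diketone 9 (not isolated)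
Conditions: PhMe (2 M), 45 °C; then 2 M aq HCl, THF, 40 °C; organic phase, TsOH·H2O (0.2 equiv), PhMe, 110 °C, azeotropic removal of water
Reagents that add atoms: none
Why: Imine 3 reacts through its enamine tautomer 7 in an aza-ene-like Michael addition in which C10 bonds to C9 of 6 while the N–H proton passes to C8 within a six-membered cyclic array, giving imine 8; aqueous acid hydrolyses 8 (and any β-enamino ester formed with freed amine) to 9, and TsOH then drives the aldol condensation of the acetyl methyl C6, through its enol, onto the protonated C5 carbonyl. The closest known reaction type is the deracemising Michael addition of 1-phenylethylamine imines of 2-substituted cyclohexanones to electron-poor alkenes, followed by Robinson-type cyclodehydration. Ring B closes by a 6-(enolendo)-exo-trig aldol addition and dehydration, which can place the double bond only at C5=C6 because C4 and C10 carry no hydrogen. C10 is set by the (R)-1-phenylethyl group: with its C–H bond in the enamine plane the phenyl group covers one face, and bonding on the other face should give 10S, the sense known for the 2-methylcyclohexanone imine of this amine. C9 is set by the compact transition state: C8 must lie over the N–H, so of the two remaining positions on C9 the one anti to C5 points away from ring A and is taken by the silyloxyethyl chain while hydrogen takes the one over ring A and the C4 methyls, which places C11 cis to the C10 methyl (9R in 10); either geometric isomer of 6 has one carbonyl cis and one trans to the chain, so both can adopt this arrangement. C8 is not controlled and need not be, because it is enolisable and becomes sp2 in step 4. The step needs regioselectivity (secured by the quaternary C4 and by the fact that only the acetyl methyl, not C8, can reach C5 in a six-membered ring), a C12 protecting group that resists hot acid (hence the diphenylsilyl ether) and no reversal of the Michael addition (hence acid, not alkoxide, for the ring closure).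

Step 4
Reactants: 10 methyl (1R,2R,8aS)-1-[2-(tert-butyldiphenylsilyloxy)ethyl]-5,5,8a-trimethyl-3-oxo-1,2,3,5,6,7,8,8a-octahydronaphthalene-2-carboxylate
Product: 11 methyl (1S,8aS)-1-[2-(tert-butyldiphenylsilyloxy)ethyl]-5,5,8a-trimethyl-3-(trifluoromethanesulfonyloxy)-1,5,6,7,8,8a-hexahydronaphthalene-2-carboxylate
Conditions: Tf2O, i-Pr2NEt, CH2Cl2, −78 → 0 °C
Reagents that add atoms: trifluoromethanesulfonic anhydride, O=S(=O)(OS(=O)(=O)C(F)(F)F)C(F)(F)F
Why: O-sulfonylation of the β-keto ester enol, which can form only toward C8 because C6 is vinylic, gives the cross-conjugated dienyl triflate; the C8 stereocentre disappears and C9 is not enolisable under these conditions.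

Step 5
Reactants: 11 methyl (1S,8aS)-1-[2-(tert-butyldiphenylsilyloxy)ethyl]-5,5,8a-trimethyl-3-(trifluoromethanesulfonyloxy)-1,5,6,7,8,8a-hexahydronaphthalene-2-carboxylate
Product: 12 methyl (1S,8aS)-1-[2-(tert-butyldiphenylsilyloxy)ethyl]-5,5,8a-trimethyl-1,5,6,7,8,8a-hexahydronaphthalene-2-carboxylate (labdane locants: 5,7-dien-17-oate)
Conditions: Pd(OAc)2 (5 mol %), PPh3 (10 mol %), HCO2H, Et3N, DMF, 60 °C
Reagents that add atoms: none
Why: Palladium-catalysed formate reduction of a vinyl triflate: oxidative addition of the C–O bond to zerovalent palladium, exchange of triflate for formate, loss of CO2 and reductive elimination of C7–H; the diene, ester and silyl ether are not reduced.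

Step 6
Reactants: 12 methyl (1S,8aS)-1-[2-(tert-butyldiphenylsilyloxy)ethyl]-5,5,8a-trimethyl-1,5,6,7,8,8a-hexahydronaphthalene-2-carboxylate
Product: 13 methyl (1S,4R,4aS,8aS)-1-[2-(tert-butyldiphenylsilyloxy)ethyl]-4,4a-epoxy-5,5,8a-trimethyl-1,4,4a,5,6,7,8,8a-octahydronaphthalene-2-carboxylate (5,6-epoxide on the α face)
Conditions: mCPBA, NaHCO3, CH2Cl2, 0 → 25 °C
Reagents that add atoms: 3-chloroperoxybenzoic acid (mCPBA), O=C(OO)c1cccc(Cl)c1
Why: Electrophilic epoxidation should pick the γ,δ-double bond C5=C6, the electron-richer alkene of a dienoate, and the α face, because the β face is covered by the axial C10 methyl and the β methyl on C4.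

Step 7
Reactants: 13 methyl (1S,4R,4aS,8aS)-1-[2-(tert-butyldiphenylsilyloxy)ethyl]-4,4a-epoxy-5,5,8a-trimethyl-1,4,4a,5,6,7,8,8a-octahydronaphthalene-2-carboxylate
Product: 15 methyl (1S,4aR,8aS)-1-[2-(tert-butyldiphenylsilyloxy)ethyl]-5,5,8a-trimethyl-4-oxo-1,4,4a,5,6,7,8,8a-octahydronaphthalene-2-carboxylate (trans-fused 7-en-6-one), via cis-fused ketone 14 (not isolated)
Conditions: BF3·OEt2 (0.3 equiv), CH2Cl2, −78 → −40 °C; aq NaHCO3; then DBU (0.2 equiv), CH2Cl2, 25 °C
Reagents that add atoms: none
Why: Meinwald rearrangement: the Lewis acid opens the epoxide at the tertiary C5 (C6 is deactivated by the enoate) and the C6 hydrogen shifts to C5 on the β face, giving the cis-fused enone 14. Its C5–H, now α to the ketone, is then equilibrated by a catalytic amine base to the more stable trans-fused 15; brief contact with a weak base is chosen to leave the vinylogous C9–H alone.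

Step 8
Reactants: 15 methyl (1S,4aR,8aS)-1-[2-(tert-butyldiphenylsilyloxy)ethyl]-5,5,8a-trimethyl-4-oxo-1,4,4a,5,6,7,8,8a-octahydronaphthalene-2-carboxylate
Product: 16 methyl (1S,4S,4aR,8aS)-1-[2-(tert-butyldiphenylsilyloxy)ethyl]-4-hydroxy-5,5,8a-trimethyl-1,4,4a,5,6,7,8,8a-octahydronaphthalene-2-carboxylate (6β-alcohol)
Conditions: NaBH4, CeCl3·7H2O, MeOH, −78 → −40 °C
Reagents that add atoms: none
Why: Luche reduction gives 1,2-addition to the enone and leaves the ester alone; hydride should enter from the α face because the β face of C6 is blocked by the syn-axial methyls on C10 and C4, giving the axial 6β-alcohol (6S).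

Step 9
Reactants: 16 methyl (1S,4S,4aR,8aS)-1-[2-(tert-butyldiphenylsilyloxy)ethyl]-4-hydroxy-5,5,8a-trimethyl-1,4,4a,5,6,7,8,8a-octahydronaphthalene-2-carboxylate
Product: 17 methyl (1S,4S,4aR,8aS)-4-hydroxy-1-(2-hydroxyethyl)-5,5,8a-trimethyl-1,4,4a,5,6,7,8,8a-octahydronaphthalene-2-carboxylate
Conditions: HF·pyridine, pyridine, THF, 0 → 25 °C
Reagents that add atoms: none
Why: Fluoride cleavage of the primary silyl ether under non-basic conditions, which avoids alkoxide-driven lactonisation of the C12 hydroxyl onto the C17 ester.

Step 10
Reactants: 17 methyl (1S,4S,4aR,8aS)-4-hydroxy-1-(2-hydroxyethyl)-5,5,8a-trimethyl-1,4,4a,5,6,7,8,8a-octahydronaphthalene-2-carboxylate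
Product: 18 methyl (1S,4S,4aR,8aS)-4-hydroxy-5,5,8a-trimethyl-1-(2-oxoethyl)-1,4,4a,5,6,7,8,8a-octahydronaphthalene-2-carboxylate
Conditions: TEMPO (0.1 equiv), PhI(OAc)2 (1.1 equiv), CH2Cl2, 0 → 25 °C
Reagents that add atoms: none
Why: Oxoammonium oxidation is strongly selective for primary alcohols; the axial 6β-carbinol, shielded by two syn-axial methyls and attached to an electron-poor alkene, is expected to remain, and without water the aldehyde is not oxidised further.

Step 11
Reactants: 18 methyl (1S,4S,4aR,8aS)-4-hydroxy-5,5,8a-trimethyl-1-(2-oxoethyl)-1,4,4a,5,6,7,8,8a-octahydronaphthalene-2-carboxylate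
Product: 19 methyl (1S,4S,4aR,8aS)-4-hydroxy-5,5,8a-trimethyl-1-[(2E)-3-methyl-4-oxobut-2-en-1-yl]-1,4,4a,5,6,7,8,8a-octahydronaphthalene-2-carboxylate
Conditions: Ph3P=C(CH3)CHO (1.3 equiv), PhMe, 80 °C
Reagents that add atoms: 2-(triphenylphosphoranylidene)propanal, CC(C=O)=P(c1ccccc1)(c1ccccc1)c1ccccc1
Why: Wittig reaction with a stabilised ylide, which should give the (E)-2-methyl enal (C11 trans to the formyl group) and is too weakly basic to affect the hydroxyl, the enoate or C9.

Step 12
Reactants: 19 methyl (1S,4S,4aR,8aS)-4-hydroxy-5,5,8a-trimethyl-1-[(2E)-3-methyl-4-oxobut-2-en-1-yl]-1,4,4a,5,6,7,8,8a-octahydronaphthalene-2-carboxylate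
Product: 20 methyl (1S,4S,4aR,8aS)-4-hydroxy-5,5,8a-trimethyl-1-[(2E)-3-methylpenta-2,4-dien-1-yl]-1,4,4a,5,6,7,8,8a-octahydronaphthalene-2-carboxylate
Conditions: Ph3PCH3Br (3.0 equiv), KOt-Bu (2.8 equiv), THF, 0 °C
Reagents that add atoms: methyltriphenylphosphonium bromide, C[P+](c1ccccc1)(c1ccccc1)c1ccccc1.[Br-]
Why: Wittig methylenation of the enal by 1,2-addition completes the diene without changing the C12=C13 geometry; the excess ylide only deprotonates the 6-hydroxyl, and the hindered conjugated ester is not attacked at 0 °C.

Step 13
Reactants: 20 methyl (1S,4S,4aR,8aS)-4-hydroxy-5,5,8a-trimethyl-1-[(2E)-3-methylpenta-2,4-dien-1-yl]-1,4,4a,5,6,7,8,8a-octahydronaphthalene-2-carboxylate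
Product: 21 (1S,4S,4aR,8aS)-4-hydroxy-5,5,8a-trimethyl-1-[(2E)-3-methylpenta-2,4-dien-1-yl]-1,4,4a,5,6,7,8,8a-octahydronaphthalene-2-carboxylic acid
Conditions: LiOH·H2O, THF/MeOH/H2O, 45 °C; then 1 M HCl to pH 3, 0 °C
Reagents that add atoms: lithium hydroxide, [Li+].[OH-]
Why: Saponification by acyl–oxygen cleavage of the conjugated methyl ester; the diene and the 6-hydroxyl are base-stable, and once the carboxylate has formed the enoate is deactivated toward γ-deprotonation.

Step 14
Reactants: 21 (1S,4S,4aR,8aS)-4-hydroxy-5,5,8a-trimethyl-1-[(2E)-3-methylpenta-2,4-dien-1-yl]-1,4,4a,5,6,7,8,8a-octahydronaphthalene-2-carboxylic acid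
Product: 23 (1S,4S,4aR,8aS)-4-acetoxy-5,5,8a-trimethyl-1-[(2E)-3-methylpenta-2,4-dien-1-yl]-1,4,4a,5,6,7,8,8a-octahydronaphthalene-2-carboxylic acid (target CNP0294871.1), via mixed acetic anhydride 22 (not isolated)
Conditions: Ac2O, DMAP (0.3 equiv), pyridine, 40 °C; then H2O, THF, 25 °C
Reagents that add atoms: acetic anhydride, CC(=O)OC(C)=O
Why: DMAP-catalysed acetylation of the hindered axial alcohol; the carboxyl group is converted in parallel into mixed anhydride 22, which is far more reactive than the secondary acetate and is hydrolysed selectively by aqueous pyridine in the work-up.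

## Compound list

1 | 2,2,6-trimethylcyclohexanone (racemic) | CC1CCCC(C)(C)C1=O | starting material
2 | (R)-1-phenylethylamine | C[C@@H](N)c1ccccc1 | starting material
3 | (R)-N-(2,2,6-trimethylcyclohexylidene)-1-phenylethanamine (both C6 epimers, C=N geometry open) | CC1CCCC(C)(C)C1=N[C@H](C)c1ccccc1 | intermediate
4 | methyl acetoacetate | CC(=O)CC(=O)OC | starting material
5 | 3-(tert-butyldiphenylsilyloxy)propanal | O=CCCO[Si](c1ccccc1)(c1ccccc1)C(C)(C)C | starting material
6 | methyl 2-acetyl-5-(tert-butyldiphenylsilyloxy)pent-2-enoate (E/Z mixture, geometry left open) | CC(=O)C(C(=O)OC)=CCCO[Si](c1ccccc1)(c1ccccc1)C(C)(C)C | intermediate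
7 | (R)-2,6,6-trimethyl-N-(1-phenylethyl)cyclohex-1-en-1-amine (enamine tautomer of 3, formed in situ) | CC1=C(N[C@H](C)c2ccccc2)C(C)(C)CCC1 | intermediate
8 | methyl (3R)-2-acetyl-5-(tert-butyldiphenylsilyloxy)-3-[(1S)-1,3,3-trimethyl-2-{[(1R)-1-phenylethyl]imino}cyclohexyl]pentanoate (C2 epimers, formed in situ) | CC(C)(C)[Si](c1ccccc1)(c1ccccc1)OCC[C@H](C(C(C)=O)C(=O)OC)[C@]1(C)CCCC(C)(C)C1=N[C@H](C)c1ccccc1 | intermediate
9 | methyl (3R)-2-acetyl-5-(tert-butyldiphenylsilyloxy)-3-[(1S)-1,3,3-trimethyl-2-oxocyclohexyl]pentanoate (C2 epimers, formed in situ) | CC(C)(C)[Si](c1ccccc1)(c1ccccc1)OCC[C@H](C(C(C)=O)C(=O)OC)[C@]1(C)CCCC(C)(C)C1=O | intermediate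
10 | methyl (1R,2R,8aS)-1-[2-(tert-butyldiphenylsilyloxy)ethyl]-5,5,8a-trimethyl-3-oxo-1,2,3,5,6,7,8,8a-octahydronaphthalene-2-carboxylate (C2 epimerisable) | CC(C)(C)[Si](c1ccccc1)(c1ccccc1)OCC[C@@H]1[C@@H](C(=O)OC)C(=O)C=C2C(C)(C)CCC[C@@]12C | intermediate
11 | methyl (1S,8aS)-1-[2-(tert-butyldiphenylsilyloxy)ethyl]-5,5,8a-trimethyl-3-(trifluoromethanesulfonyloxy)-1,5,6,7,8,8a-hexahydronaphthalene-2-carboxylate | CC(C)(C)[Si](c1ccccc1)(c1ccccc1)OCC[C@@H]1C(C(=O)OC)=C(OS(=O)(=O)C(F)(F)F)C=C2C(C)(C)CCC[C@@]12C | intermediate
12 | methyl (1S,8aS)-1-[2-(tert-butyldiphenylsilyloxy)ethyl]-5,5,8a-trimethyl-1,5,6,7,8,8a-hexahydronaphthalene-2-carboxylate | CC(C)(C)[Si](c1ccccc1)(c1ccccc1)OCC[C@@H]1C(C(=O)OC)=CC=C2C(C)(C)CCC[C@@]12C | intermediate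
13 | methyl (1S,4R,4aS,8aS)-1-[2-(tert-butyldiphenylsilyloxy)ethyl]-4,4a-epoxy-5,5,8a-trimethyl-1,4,4a,5,6,7,8,8a-octahydronaphthalene-2-carboxylate | CC(C)(C)[Si](c1ccccc1)(c1ccccc1)OCC[C@@H]1C(C(=O)OC)=C[C@H]3O[C@]32C(C)(C)CCC[C@@]12C | intermediate
14 | methyl (1S,4aS,8aS)-1-[2-(tert-butyldiphenylsilyloxy)ethyl]-5,5,8a-trimethyl-4-oxo-1,4,4a,5,6,7,8,8a-octahydronaphthalene-2-carboxylate (cis-fused, formed in situ) | CC(C)(C)[Si](c1ccccc1)(c1ccccc1)OCC[C@@H]1C(C(=O)OC)=CC(=O)[C@H]2C(C)(C)CCC[C@@]12C | intermediate
15 | methyl (1S,4aR,8aS)-1-[2-(tert-butyldiphenylsilyloxy)ethyl]-5,5,8a-trimethyl-4-oxo-1,4,4a,5,6,7,8,8a-octahydronaphthalene-2-carboxylate (trans-fused) | CC(C)(C)[Si](c1ccccc1)(c1ccccc1)OCC[C@@H]1C(C(=O)OC)=CC(=O)[C@@H]2C(C)(C)CCC[C@@]12C | intermediate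
16 | methyl (1S,4S,4aR,8aS)-1-[2-(tert-butyldiphenylsilyloxy)ethyl]-4-hydroxy-5,5,8a-trimethyl-1,4,4a,5,6,7,8,8a-octahydronaphthalene-2-carboxylate | CC(C)(C)[Si](c1ccccc1)(c1ccccc1)OCC[C@@H]1C(C(=O)OC)=C[C@H](O)[C@@H]2C(C)(C)CCC[C@@]12C | intermediate
17 | methyl (1S,4S,4aR,8aS)-4-hydroxy-1-(2-hydroxyethyl)-5,5,8a-trimethyl-1,4,4a,5,6,7,8,8a-octahydronaphthalene-2-carboxylate | OCC[C@@H]1C(C(=O)OC)=C[C@H](O)[C@@H]2C(C)(C)CCC[C@@]12C | intermediate
18 | methyl (1S,4S,4aR,8aS)-4-hydroxy-5,5,8a-trimethyl-1-(2-oxoethyl)-1,4,4a,5,6,7,8,8a-octahydronaphthalene-2-carboxylate | O=CC[C@@H]1C(C(=O)OC)=C[C@H](O)[C@@H]2C(C)(C)CCC[C@@]12C | intermediate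
19 | methyl (1S,4S,4aR,8aS)-4-hydroxy-5,5,8a-trimethyl-1-[(2E)-3-methyl-4-oxobut-2-en-1-yl]-1,4,4a,5,6,7,8,8a-octahydronaphthalene-2-carboxylate | O=C/C(C)=C/C[C@@H]1C(C(=O)OC)=C[C@H](O)[C@@H]2C(C)(C)CCC[C@@]12C | intermediate
20 | methyl (1S,4S,4aR,8aS)-4-hydroxy-5,5,8a-trimethyl-1-[(2E)-3-methylpenta-2,4-dien-1-yl]-1,4,4a,5,6,7,8,8a-octahydronaphthalene-2-carboxylate | C=C/C(C)=C/C[C@@H]1C(C(=O)OC)=C[C@H](O)[C@@H]2C(C)(C)CCC[C@@]12C | intermediate
21 | (1S,4S,4aR,8aS)-4-hydroxy-5,5,8a-trimethyl-1-[(2E)-3-methylpenta-2,4-dien-1-yl]-1,4,4a,5,6,7,8,8a-octahydronaphthalene-2-carboxylic acid | C=C/C(C)=C/C[C@@H]1C(C(=O)O)=C[C@H](O)[C@@H]2C(C)(C)CCC[C@@]12C | intermediate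
22 | acetic (1S,4S,4aR,8aS)-4-acetoxy-5,5,8a-trimethyl-1-[(2E)-3-methylpenta-2,4-dien-1-yl]-1,4,4a,5,6,7,8,8a-octahydronaphthalene-2-carboxylic anhydride (formed in situ) | C=C/C(C)=C/C[C@@H]1C(C(=O)OC(C)=O)=C[C@H](OC(C)=O)[C@@H]2C(C)(C)CCC[C@@]12C | intermediate
23 | (1S,4S,4aR,8aS)-4-acetoxy-5,5,8a-trimethyl-1-[(2E)-3-methylpenta-2,4-dien-1-yl]-1,4,4a,5,6,7,8,8a-octahydronaphthalene-2-carboxylic acid; labdane locants (5R,6S,9S,10S,12E); CNP0294871.1 | C=C/C(C)=C/C[C@@H]1C(C(=O)O)=C[C@H](OC(C)=O)[C@@H]2C(C)(C)CCC[C@@]12C | target

## Step count and least certain steps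

Total: 14 steps. Longest linear sequence: 13 steps (steps 1 and 3 to 14, from 1); step 2 is a one-step branch.

**Step 3 (key step).** The most likely failure is that ring closure stalls. Addition of the C6 enol to a carbonyl carbon held between the quaternary C4 and C10 is slow, so during long heating in acid, cleavage of the silyl ether followed by lactonisation of O12 onto C17, or acid-induced reversal of the Michael addition, can overtake it. A second weakness is slow C–C bond formation by the congested enamine, whose N-substituent is pushed toward the C4 methyls, which gives the acceptor time to deconjugate. The fallback sets out from 9, isolated after the hydrolysis. Treatment with lithium diisopropylamide (2.2 equiv) in THF at −78 → 0 °C would form the 1,3-dianion of the β-keto ester, whose terminal carbon C6 adds irreversibly to the non-enolisable C5 carbonyl to give the ketol methyl (1R,8aS)-1-[2-(tert-butyldiphenylsilyloxy)ethyl]-4a-hydroxy-5,5,8a-trimethyl-3-oxodecahydronaphthalene-2-carboxylate F1. Mild acid (catalytic TsOH, 25–50 °C) would then dehydrate it through the C6 enol, and the route is rejoined at 10. This replaces an equilibrium condensation by a kinetically controlled carbanion addition followed by a separate dehydration.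

**Step 7.** The most likely failure is partition of the C5 cation away from the hydride shift: migration of C7 (ring contraction to a cyclopentene aldehyde), migration of a methyl group from C4 or C10, or capture by fluoride. In addition, the base treatment may move the equilibrium at C9 as well as at C5. The fallback avoids both the cation and the 6-ketone and sets out from 12. N-Bromosuccinimide in aqueous acetone at 0 °C would form the bromonium ion on the α face, and water would open it at C6 in the trans-diaxial sense to give the bromohydrin methyl (1R,4S,4aS,8aS)-4a-bromo-1-[2-(tert-butyldiphenylsilyloxy)ethyl]-4-hydroxy-5,5,8a-trimethyl-1,4,4a,5,6,7,8,8a-octahydronaphthalene-2-carboxylate F2. Bu3SnH with catalytic AIBN in PhMe at 80 °C would then remove bromine through the tertiary C5 radical, which should take hydrogen from the open α face. The route is rejoined at 16, so steps 6 to 8 are replaced.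

**Step 1.** The most likely failure is incomplete condensation. Addition of an α-branched amine to a carbonyl between a quaternary and a tertiary carbon is slow even with TiCl4, and unreacted ketone is hard to separate from a hydrolytically labile imine. The fallback forms the C–N bond by cross-coupling and sets out from 1. Lithium diisopropylamide in THF at −78 °C followed by N-phenylbis(trifluoromethanesulfonimide) would give the only possible enol triflate, 2,6,6-trimethylcyclohex-1-en-1-yl trifluoromethanesulfonate F3. Coupling with 2 (Pd2(dba)3, BINAP, Cs2CO3, PhMe, 100 °C; oxidative addition to zerovalent palladium, amine binding, reductive elimination) would give 7, which tautomerises, and the route is rejoined at 3.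

**Step 13.** The most likely failure is that slow hydrolysis of the shielded conjugated ester leaves time for base-promoted side reactions: a 1,3-proton shift of the γ-hydroxy enoate through its dienolate to a saturated 6-keto ester, or migration of C7=C8 toward C9. The fallback changes the order and the mechanism of ester cleavage and sets out from 20. Acetylation (Ac2O, DMAP, pyridine) would give methyl (1S,4S,4aR,8aS)-4-acetoxy-5,5,8a-trimethyl-1-[(2E)-3-methylpenta-2,4-dien-1-yl]-1,4,4a,5,6,7,8,8a-octahydronaphthalene-2-carboxylate F4. LiI in pyridine at reflux would then remove the methyl group by SN2 attack of iodide at O–CH3, which cannot touch the acetate because its alkyl carbon is secondary and shielded. After acidification the route is rejoined at 23, so steps 13 and 14 are replaced.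

## Further compounds

F1 | step 3 | methyl (1R,8aS)-1-[2-(tert-butyldiphenylsilyloxy)ethyl]-4a-hydroxy-5,5,8a-trimethyl-3-oxodecahydronaphthalene-2-carboxylate (C2 and C4a open) | CC(C)(C)[Si](c1ccccc1)(c1ccccc1)OCC[C@@H]1C(C(=O)OC)C(=O)CC2(O)C(C)(C)CCC[C@@]12C
F2 | step 7 | methyl (1R,4S,4aS,8aS)-4a-bromo-1-[2-(tert-butyldiphenylsilyloxy)ethyl]-4-hydroxy-5,5,8a-trimethyl-1,4,4a,5,6,7,8,8a-octahydronaphthalene-2-carboxylate | CC(C)(C)[Si](c1ccccc1)(c1ccccc1)OCC[C@@H]1C(C(=O)OC)=C[C@H](O)[C@]2(Br)C(C)(C)CCC[C@@]12C
F3 | step 1 | 2,6,6-trimethylcyclohex-1-en-1-yl trifluoromethanesulfonate | CC1=C(OS(=O)(=O)C(F)(F)F)C(C)(C)CCC1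
F4 | step 13 | methyl (1S,4S,4aR,8aS)-4-acetoxy-5,5,8a-trimethyl-1-[(2E)-3-methylpenta-2,4-dien-1-yl]-1,4,4a,5,6,7,8,8a-octahydronaphthalene-2-carboxylate | C=C/C(C)=C/C[C@@H]1C(C(=O)OC)=C[C@H](OC(C)=O)[C@@H]2C(C)(C)CCC[C@@]12C
A1 | alternative 1 | methyl trans-3-methyl-5-oxo-2-(2-oxo-1,3-oxazolidine-3-carbonyl)cyclohex-3-ene-1-carboxylate (1S,2R) | O=C1OCCN1C(=O)[C@@H]1[C@@H](C(=O)OC)CC(=O)C=C1C
A2 | alternative 1 | (Z)-2,4-bis(trimethylsilyloxy)penta-1,3-diene | C=C(O[Si](C)(C)C)/C=C(/C)O[Si](C)(C)C
A3 | alternative 1 | methyl (E)-4-oxo-4-(2-oxo-1,3-oxazolidin-3-yl)but-2-enoate | COC(=O)/C=C/C(=O)N1CCOC1=O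
A4 | alternative 2 | trans-fused cycloadduct: C6 triisopropylsilyl enol ether, C9 formyl, C8 tert-butyldimethylsilyloxymethyl, C10 methyl (labdane locants) | O=C[C@@H]1[C@H](CO[Si](C)(C)C(C)(C)C)C=C(O[Si](C(C)C)(C(C)C)C(C)C)[C@@H]2C(C)(C)CCC[C@@]12C
A5 | alternative 2 | (2E,8Z,10E)-12-(tert-butyldimethylsilyloxy)-3,7,7-trimethyl-9-(triisopropylsilyloxy)dodeca-2,8,10-trienal | O=C/C=C(\C)CCCC(C)(C)/C=C(O[Si](C(C)C)(C(C)C)C(C)C)/C=C/CO[Si](C)(C)C(C)(C)C
A6 | alternative 3 | 2-(but-2-yn-1-yl)-3-methyl-3-(4-methylpent-3-en-1-yl)cyclohexan-1-one, butynyl cis to methyl | CC#CC[C@@H]1C(=O)CCC[C@@]1(C)CCC=C(C)C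
A7 | alternative 3 | 3-methylcyclohex-2-en-1-one | CC1=CC(=O)CCC1
A8 | alternative 3 | (4-methylpent-3-en-1-yl)magnesium bromide | CC(C)=CCC[Mg]Br
A9 | alternative 3 | 1-bromobut-2-yne | CC#CCBr
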